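## The problem

Target 14 is a linear bromophlorethol: three benzene rings joined only by two diaryl ether oxygens, with seven free phenolic hydroxyls and one bromine. It has no stereocentre and no ring to close, so the whole task is regiochemical. Ring A is a 3,5-dihydroxyphenyl group, ring B carries the ring A oxygen at C1, hydroxyls at C2 and C6 and the ring C oxygen at C4, and ring C is a phloroglucinol bound through an oxygen flanked by two hydroxyls, with bromine at C3. Each ether oxygen is therefore bound on one side to a carbon with two ortho oxygen substituents, so each diaryl ether must be made from a hindered, electron-rich phenol, and neither ring B at C1 nor ring C can serve as an electrophile in an ordinary arylation. All three rings are strongly activated toward electrophiles, so a late bromination could not be confined to one carbon of ring C; the bromine has to be placed before the rings are joined, and every later step must spare the C–Br bond (no hydrogenolysis, no hot zerovalent palladium). The free heptaphenol is polar and air-sensitive, so the hydroxyls must stay masked until the end by groups that come off without reduction. The enabling feature is that the oxygens at C2, C4 and C6 of ring B lie ortho, para and ortho to C1: an acceptor at C1 activates exactly these three carbons for nucleophilic aromatic substitution, and a formyl group is such an acceptor that can afterwards be exchanged for the C1 oxygen by peracid oxidation.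

## Retrosynthesis

**14 ⇒ 13.** The seven O–CH3 bonds are cut last. Methyl ethers survive alkoxide, carbonate, peracid and copper, and BBr3 removes them without touching the aryl bromide. Benzyl ethers would call for hydrogenolysis, which endangers C–Br, and silyl ethers would not survive methoxide. Heptamethyl ether 13 is a stable, non-polar compound that can be purified normally. The forward step must cleave all seven ethers.

**13 ⇒ 11 + 12.** The O–C(ring A) bond is cut, not the O–C1(ring B) bond. The latter would need an electrophilic carbon between two methoxy groups on an electron-rich ring. Ring A becomes the commercial boronic acid 12 and ring B the phenol 11. An oxidative copper coupling at room temperature is chosen because it leaves the aryl bromide alone, which a heated Ullmann or a palladium etherification might not. The forward reaction has to arylate a phenol flanked by two methoxy groups.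

**11 ⇒ 9.** The C1–O bond of ring B is traced back to a C1–CHO bond (Baeyer–Villiger oxidation of the aldehyde, then cleavage of the formate). Ring B in 9 has two ortho methoxy groups and a para aryloxy group, so aryl migration should be clean. This turns a 1,2,3,5-tetraoxygenated ring into a benzaldehyde with heteroatoms at C2, C4 and C6.

**9 ⇒ 4 + 5 + 6.** The three C–O bonds at C2, C4 and C6 of ring B are cut together. The precursors are phenol 4, 2,4,6-trifluorobenzaldehyde 5 and two moles of sodium methoxide 6, one for each ortho fluoride. Compared with coupling 4 to a preformed 4-halo-2,6-dimethoxybenzaldehyde, this builds the whole oxygenation pattern of ring B from a commodity aldehyde in one flask and needs no metal near the C–Br bond. The order is fixed by selectivity: the bulky phenoxide must choose the para fluoride while all three are present, and methoxide then finds only the two equivalent ortho fluorides. The forward step needs para selectivity in the first substitution and a methoxide charge held close to the two moles that the equation demands.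

**4 ⇒ 2 ⇒ 1.** The phenolic C–O bond of 4 is again traced to a formyl group, and the C–Br bond is then cut to give 2,4,6-trimethoxybenzaldehyde 1. In 1 the only free ring positions, C3 and C5, are equivalent, so monobromination is a matter of stoichiometry, and it is done before any other ring is present. The route is six steps from 1.

## Roads not taken

**Alternative 1:** Ring B would be built from carbon fragments in a Danheiser-type benzannulation. Heating the cyclobutenone A2 (ring A already attached through oxygen at C4) opens it to a vinylketene. This adds the aryl ethynyl ether A3 (ring C attached through oxygen); ring opening and 6π-electrocyclisation then give phenol A1 with three new C–C bonds. Its merits are real. Both ether oxygens are introduced on non-aromatic carbons before ring B exists, so the arylation of a di-ortho-substituted phenol (step 5 here) is avoided, and the substitution pattern of ring B follows from the mechanism, not from a choice among fluorides. In these two respects it is the better road. Its weak points lie elsewhere. A1 has no bromine, so ring C must be brominated late, in competition with ring A and with the new free phenol on ring B. A1 carries benzyl, ethyl and methyl ethers, which need more than one deprotection logic. A3 needs a multi-step conversion of a hindered phenol into a sensitive ynol ether, and A2 needs a ketene cycloaddition. The sequence would be at least nine or ten steps. The chosen plan sets against this a bromine fixed in step 1 on an isolated ring, three commercial building blocks and six steps.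

**Alternative 2:** Two C–C bonds of ring B would be formed by a double Claisen-type condensation. The dienolate of the aryloxyglutaconate A6 (brominated ring C attached) would be acylated at both termini by the aryloxymalonate A5 (ring A attached), giving the isophthalate A4. This is convergent, has the bromine in place from the start, and makes both ether bonds by alkylation or conjugate addition of phenols on aliphatic carbon, so it too avoids the hindered arylation. On early bromination it equals the chosen plan. Its weaknesses are in the ring-forming step and afterwards. A5 has an acidic C–H between two esters, and the base needed for the dienolate of A6 would turn it into an unreactive enolate, so more activated acyl derivatives would be needed and O-acylation then competes. A4 is a crowded hexasubstituted benzene, and its two ester groups must be removed by saponification and double decarboxylation before demethylation. The chosen plan sets against it well-understood steps (SNAr, peracid oxidation), no carbon that must later be excised, and two or three fewer steps.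

**Alternative 3:** The three hydroxyls of ring C would come from three formyl groups. Trialdehyde A8 would be oxidised with a peracid to a triformate and methanolysed to triol A7. A8 itself would come from SNAr of phenol A9 on a benzene-1,3,5-tricarbaldehyde with a single leaving group at C2. This uses the same latent-phenol device as the chosen plan, three times at once. The SNAr that makes A8 has no regiochemical question, which is cleaner than the para/ortho issue of step 3. A7 also has ring C as a free triol beside methylated rings A and B, a possible handle for directing bromine to ring C. The drawbacks are mechanistic. Aryl migration in peracid oxidation needs an electron-rich ring, and in A8 the ring carries three acceptors against one aryloxy donor, so hydride migration to carboxylic acids should compete. A7 has no bromine, and monobromination of a free phloroglucinol ring with two equivalent, still activated positions is hard to stop. A9 needs the same hindered phenol arylation as step 5, so that difficulty is not avoided. The chosen plan uses one formyl group at a time, each on an electron-rich ring, and places bromine first.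

Key step: step 3

## Route

Step 1
Reactants: 1 2,4,6-trimethoxybenzaldehyde
Product: 2 3-bromo-2,4,6-trimethoxybenzaldehyde
Conditions: NBS (1.0 equiv), MeCN, 0 °C to rt, dark
Reagents that add atoms: N-bromosuccinimide, O=C1CCC(=O)N1Br
Why: Electrophilic aromatic bromination; C3 and C5 are the only free positions, are equivalent and are activated by all three methoxy groups, and the first bromine deactivates the ring enough for one equivalent of NBS to stop at the monobromide.

Step 2
Reactants: 2 3-bromo-2,4,6-trimethoxybenzaldehyde
Product: 4 3-bromo-2,4,6-trimethoxyphenol, via 3-bromo-2,4,6-trimethoxyphenyl formate 3 (not isolated)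
Conditions: mCPBA (1.3 equiv), CH2Cl2, 0 °C to rt; aq. Na2S2O3/NaHCO3 wash; crude formate, K2CO3 (0.2 equiv), MeOH, rt, argon
Reagents that add atoms: 3-chloroperoxybenzoic acid, OOC(=O)c1cccc(Cl)c1
Why: Baeyer–Villiger (Dakin-type) oxidation; the ring with three methoxy groups migrates in preference to hydride in the Criegee adduct, and the aryl formate is methanolysed by catalytic base after the excess peracid is destroyed, so the electron-rich phenol never meets the oxidant.

Step 3
Reactants: 4 3-bromo-2,4,6-trimethoxyphenol; 5 2,4,6-trifluorobenzaldehyde; 6 sodium methoxide
Product: 9 4-(3-bromo-2,4,6-trimethoxyphenoxy)-2,6-dimethoxybenzaldehyde, via 2,6-difluoro diaryl ether aldehyde 7 (not isolated), via 2-fluoro-6-methoxy diaryl ether aldehyde 8 (not isolated)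
Conditions: 4 (1.05 equiv), KOt-Bu (1.0 equiv), dry DMF, 0 °C; 5 (1.0 equiv), −20 °C to rt; then 6 (2.2 equiv, solution in MeOH), rt to 50 °C
Reagents that add atoms: sodium methoxide (second mole of 6), [Na+].[O-]C
Why: Each of the three substitutions is an addition–elimination (SNAr) through a Meisenheimer anion whose charge is taken up by the formyl group; the closest known reaction type is the sequential substitution of polyfluorobenzaldehydes by phenoxides and alkoxides. The potassium phenoxide of 4, preformed with slightly less than one equivalent of KOt-Bu so that neither free tert-butoxide nor an acidic by-product that would consume methoxide is present, adds at C4 of 5 and fluoride leaves to give 7. Para selectivity rests on two features: the nucleophile is flanked by two methoxy groups and avoids the fluorides next to the formyl group, and in DMF with potassium as counter-ion there is no tight ion pair that the carbonyl oxygen could steer to an ortho carbon. Two moles of the small methoxide then replace the two equivalent ortho fluorides one after the other by way of 8, so the equation consumes one mole of 4, one of 5 and two of 6. The oxygen substituents already installed sit meta to the carbon under attack, not on the carbons that carry the negative charge, so they slow the later substitutions only slightly. Fluoride is replaced in preference to the aryloxy group because addition at a C–F carbon is faster, and keeping methoxide near two equivalents at moderate temperature protects the C4 ether. Addition of methoxide to the formyl group is reversible, and dry conditions keep out hydroxide, which could cleave the formyl group from a 2,6-dihalobenzaldehyde. Three C–O bonds of ring B are formed in one flask; no ring closes and no stereocentre arises.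

Step 4
Reactants: 9 4-(3-bromo-2,4,6-trimethoxyphenoxy)-2,6-dimethoxybenzaldehyde
Product: 11 4-(3-bromo-2,4,6-trimethoxyphenoxy)-2,6-dimethoxyphenol, via aryl formate 10 (not isolated)
Conditions: mCPBA (1.3 equiv), CH2Cl2, 0 °C to rt; aq. Na2S2O3/NaHCO3 wash; crude formate, K2CO3 (0.2 equiv), MeOH, rt, argon
Reagents that add atoms: 3-chloroperoxybenzoic acid, OOC(=O)c1cccc(Cl)c1
Why: Baeyer–Villiger (Dakin-type) oxidation; ring B with two ortho methoxy groups and a para aryloxy group migrates readily, so the formyl group that activated the SNAr steps is exchanged for the C1 oxygen, and the formate is methanolysed after the peracid is quenched.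

Step 5
Reactants: 11 4-(3-bromo-2,4,6-trimethoxyphenoxy)-2,6-dimethoxyphenol; 12 3,5-dimethoxyphenylboronic acid
Product: 13 2-bromo-4-[4-(3,5-dimethoxyphenoxy)-3,5-dimethoxyphenoxy]-1,3,5-trimethoxybenzene
Conditions: 12 (2.5 equiv), Cu(OAc)2 (2.0 equiv), pyridine (5 equiv), 4 Å MS, CH2Cl2, rt
Reagents that add atoms: none
Why: Chan–Lam (Chan–Evans–Lam) O-arylation; the aryl group passes from boron to a divalent copper phenoxide, a second divalent copper oxidises this to a trivalent aryl copper phenoxide, and reductive elimination forms the C–O bond at room temperature, where the hindered aryl bromide is inert; the copper salt is used as the stoichiometric oxidant and molecular sieves suppress hydroxylation of 12.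

Step 6
Reactants: 13 2-bromo-4-[4-(3,5-dimethoxyphenoxy)-3,5-dimethoxyphenoxy]-1,3,5-trimethoxybenzene
Product: 14 2-bromo-4-[4-(3,5-dihydroxyphenoxy)-3,5-dihydroxyphenoxy]benzene-1,3,5-triol
Conditions: BBr3 (12 equiv, 1 M in CH2Cl2), CH2Cl2, −78 °C to rt; MeOH then H2O, 0 °C, argon
Reagents that add atoms: none
Why: Lewis acid cleavage of aryl methyl ethers; boron binds each ether oxygen and bromide attacks the methyl group, so all seven methyl groups leave as bromomethane while the diaryl ether bonds and the aryl bromide, which have no such SN2 pathway, remain.

## Compound list

1 | 2,4,6-trimethoxybenzaldehyde | COc1cc(OC)c(C=O)c(OC)c1 | starting material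
2 | 3-bromo-2,4,6-trimethoxybenzaldehyde | COc1cc(OC)c(Br)c(OC)c1C=O | intermediate
3 | 3-bromo-2,4,6-trimethoxyphenyl formate | COc1cc(OC)c(Br)c(OC)c1OC=O | intermediate
4 | 3-bromo-2,4,6-trimethoxyphenol | COc1cc(OC)c(Br)c(OC)c1O | intermediate
5 | 2,4,6-trifluorobenzaldehyde | O=Cc1c(F)cc(F)cc1F | starting material
6 | sodium methoxide | [Na+].[O-]C | starting material
7 | 4-(3-bromo-2,4,6-trimethoxyphenoxy)-2,6-difluorobenzaldehyde | O=Cc1c(F)cc(Oc2c(OC)cc(OC)c(Br)c2OC)cc1F | intermediate
8 | 4-(3-bromo-2,4,6-trimethoxyphenoxy)-2-fluoro-6-methoxybenzaldehyde | COc1cc(Oc2c(OC)cc(OC)c(Br)c2OC)cc(F)c1C=O | intermediate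
9 | 4-(3-bromo-2,4,6-trimethoxyphenoxy)-2,6-dimethoxybenzaldehyde | COc1cc(Oc2c(OC)cc(OC)c(Br)c2OC)cc(OC)c1C=O | intermediate
10 | 4-(3-bromo-2,4,6-trimethoxyphenoxy)-2,6-dimethoxyphenyl formate | COc1cc(Oc2c(OC)cc(OC)c(Br)c2OC)cc(OC)c1OC=O | intermediate
11 | 4-(3-bromo-2,4,6-trimethoxyphenoxy)-2,6-dimethoxyphenol | COc1cc(Oc2c(OC)cc(OC)c(Br)c2OC)cc(OC)c1O | intermediate
12 | 3,5-dimethoxyphenylboronic acid | COc1cc(OC)cc(B(O)O)c1 | starting material
13 | 2-bromo-4-[4-(3,5-dimethoxyphenoxy)-3,5-dimethoxyphenoxy]-1,3,5-trimethoxybenzene | COc1cc(OC)cc(Oc2c(OC)cc(Oc3c(OC)cc(OC)c(Br)c3OC)cc2OC)c1 | intermediate
14 | 2-bromo-4-[4-(3,5-dihydroxyphenoxy)-3,5-dihydroxyphenoxy]benzene-1,3,5-triol | Oc1cc(O)cc(Oc2c(O)cc(Oc3c(O)cc(O)c(Br)c3O)cc2O)c1 | target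

## Step count and risks

Total step count: 6. Longest linear sequence: 6 steps (1 → 2 → 4 → 9 → 11 → 13 → 14); 5, 6 and 12 are bought.

**Step 3 (key step).**
- Regiochemistry: the phenoxide may attack an ortho fluoride. There are two of them against one para fluoride, and any contact ion pair can be drawn toward the carbonyl oxygen.
- Methoxide stage: the aryloxy group at C4 may be exchanged for methoxide, the formyl group may be cleaved if hydroxide is present, or the third substitution may stall on the now more electron-rich ring.
- Fallback: this sets out from 4 and gives up the threefold substitution while keeping the formyl group as the latent C1 oxygen. Phenol 4 would be coupled with commercial 4-bromo-2,6-dimethoxybenzaldehyde F1 in an Ullmann-type etherification (CuI, picolinic acid, K3PO4, DMSO, 80 °C). F1 already has both methoxy groups, so no regiochemical question remains. Its unhindered, formyl-activated C–Br bond should react well before the C–Br bond of 4, which is flanked by two methoxy groups on an electron-rich ring. The fallback comes back to the route at 9.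

**Step 5.**
- Coupling: the phenol of 11 lies between two methoxy groups, so its binding to copper and the C–O reductive elimination may be slow.
- Competing reactions: oxidation of the electron-rich phenol by divalent copper, and protodeboronation or hydroxylation of 12 followed by arylation of the phenol so formed.
- Fallback: this sets out from 11 and uses a metal-free arylation with (3,5-dimethoxyphenyl)(2,4,6-trimethoxyphenyl)iodonium 4-methylbenzenesulfonate F2. F2 would be prepared in one pot from 1-iodo-3,5-dimethoxybenzene, mCPBA, TsOH and 1,3,5-trimethoxybenzene. The potassium phenoxide of 11 (KOt-Bu, THF, 0 °C to rt) attacks the hypervalent iodine, and ligand coupling transfers the less electron-rich 3,5-dimethoxyphenyl group. The trimethoxyphenyl group acts as the non-transferred ligand. This reaction type tolerates ortho-disubstituted phenols and aryl bromides. It comes back to the route at 13.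

**Step 6.**
- Cleavage: demethylation may be incomplete at the hindered methoxy groups beside the ether oxygens, leaving mixtures of partly methylated polyphenols that cannot be separated as free phenols.
- Isolation: the heptaphenol may oxidise in air on silica.
- Bromine: prolonged contact of the bromophloroglucinol ring with HBr may lead to migration or loss of bromine.
- Fallback: this sets out from 13 and changes the isolation to capture and release. After the BBr3 treatment and a cold quench, the crude phenol mixture is acetylated at once (Ac2O, pyridine, DMAP) to 2-bromo-4-[3,5-diacetoxy-4-(3,5-diacetoxyphenoxy)phenoxy]benzene-1,3,5-triyl triacetate F3. F3 is stable and can be chromatographed away from under-cleaved material, which can be resubmitted. Acid-catalysed methanolysis of F3 (HCl in MeOH from AcCl, degassed, rt) and evaporation then give the free heptaphenol without chromatography, so the fallback comes back to the route at 14.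

**Step 1.**
- Selectivity: a second bromination at C5, or ipso attack at the formyl-bearing carbon (also activated by three methoxy groups) with loss of the formyl group.
- Fallback: this does not set out from a compound of the route; commercial 2-bromo-1,3,5-trimethoxybenzene F4 takes the place of 1 and is formylated (Vilsmeier–Haack, POCl3, DMF, 0 to 60 °C). Its two free positions are equivalent, so a single aldehyde should result. This comes back to the route at 2.

## Further compounds

F1 | step 3 | 4-bromo-2,6-dimethoxybenzaldehyde | COc1cc(Br)cc(OC)c1C=O
F2 | step 5 | (3,5-dimethoxyphenyl)(2,4,6-trimethoxyphenyl)iodonium 4-methylbenzenesulfonate | COc1cc(OC)cc([I+]c2c(OC)cc(OC)cc2OC)c1.Cc1ccc(cc1)S(=O)(=O)[O-]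
F3 | step 6 | 2-bromo-4-[3,5-diacetoxy-4-(3,5-diacetoxyphenoxy)phenoxy]benzene-1,3,5-triyl triacetate | CC(=O)Oc1cc(OC(C)=O)cc(Oc2c(OC(C)=O)cc(Oc3c(OC(C)=O)cc(OC(C)=O)c(Br)c3OC(C)=O)cc2OC(C)=O)c1
F4 | step 1 | 2-bromo-1,3,5-trimethoxybenzene | COc1cc(OC)c(Br)c(OC)c1
A1 | alternative 1 | 5-(2-benzyloxy-4,6-dimethoxyphenoxy)-2-(3,5-dimethoxyphenoxy)-3-ethoxyphenol | CCOc1cc(Oc2c(OCc3ccccc3)cc(OC)cc2OC)cc(O)c1Oc1cc(OC)cc(OC)c1
A2 | alternative 1 | 4-(3,5-dimethoxyphenoxy)-3-ethoxycyclobut-2-en-1-one (racemic) | CCOC1=CC(=O)C1Oc1cc(OC)cc(OC)c1
A3 | alternative 1 | 1-(benzyloxy)-2-(ethynyloxy)-3,5-dimethoxybenzene | C#COc1c(OCc2ccccc2)cc(OC)cc1OC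
A4 | alternative 2 | dimethyl 2-(3-bromo-2,4,6-trimethoxyphenoxy)-5-(3,5-dimethoxyphenoxy)-4,6-dihydroxyisophthalate | COC(=O)c1c(O)c(Oc2cc(OC)cc(OC)c2)c(O)c(C(=O)OC)c1Oc1c(OC)cc(OC)c(Br)c1OC
A5 | alternative 2 | dimethyl 2-(3,5-dimethoxyphenoxy)propanedioate | COC(=O)C(Oc1cc(OC)cc(OC)c1)C(=O)OC
A6 | alternative 2 | dimethyl (E)-3-(3-bromo-2,4,6-trimethoxyphenoxy)pent-2-enedioate | COC(=O)C/C(Oc1c(OC)cc(OC)c(Br)c1OC)=C\C(=O)OC
A7 | alternative 3 | 2-[4-(3,5-dimethoxyphenoxy)-3,5-dimethoxyphenoxy]benzene-1,3,5-triol | Oc1cc(O)c(Oc2cc(OC)c(Oc3cc(OC)cc(OC)c3)c(OC)c2)c(O)c1
A8 | alternative 3 | 2-[4-(3,5-dimethoxyphenoxy)-3,5-dimethoxyphenoxy]benzene-1,3,5-tricarbaldehyde | O=Cc1cc(C=O)c(Oc2cc(OC)c(Oc3cc(OC)cc(OC)c3)c(OC)c2)c(C=O)c1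
A9 | alternative 3 | 4-(3,5-dimethoxyphenoxy)-3,5-dimethoxyphenol | COc1cc(OC)cc(Oc2c(OC)cc(O)cc2OC)c1
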